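## Structural features

The target is a flavonol with no stereocentre: a chromen-4-one in which ring A (benzo) and ring C (pyranone) share the C4a–C8a bond, with ring B, a para-substituted phenyl, attached at C2. Ring A is penta-substituted, with hydroxyls at C5 (hydrogen-bonded to the C4 carbonyl) and C7, a methoxy group at C8 and only C6–H left. Ring C carries the 3-hydroxyl next to the carbonyl, and ring B carries a 3-methylbut-2-enyl (prenyl) ether at C4′. The prenyl aryl ether is the fragile group: acid, hydrogenolysis, electrophilic oxidants or halogen sources (which attack its trisubstituted alkene), zerovalent palladium with an amine at high temperature, and heating above about 150 °C (Claisen rearrangement) all endanger it; the 3-hydroxy-4-pyranone unit is also air-sensitive in strong base. The real difficulty is regiochemical: four oxygens must be told apart, the methoxy group must end at C8 and not at C6 (the isomer that forms whenever the other oxygen ortho to the acyl carbon closes ring C, and that acid can produce by ring opening and reclosure), and C3 must be oxygenated in the presence of the prenyl alkene. Ring A hides a mirror plane through C8 and C5, so a symmetrical 2-methoxyresorcinol derivative can be desymmetrised by one iodination. The key step exploits ring C: the single carbonyl carbon C4 between C4a and C3 comes from carbon monoxide, C3 and C2 from the triple bond of an arylacetylene that brings ring B, and C4a and O1 from an ortho-iodophenol ester of ring A, so that C4a–C4, C4–C3 and O1–C2 are made in one operation.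

## Logic of the disconnections

**20 from 19.** The last bonds cut are the two O–Si bonds at O5 and O7. Fluoride is the one deprotecting agent that touches neither the allylic ether nor the enolised ring C, so both phenols stay silylated to the end. The gain is that no free phenol is carried through base or oxidant. The demand is a buffered fluoride source and exclusion of air.

**19 from 16.** The C3–O bond is cut next. C3 leaves the ring-forming step as C–H, and that vinylic C–H, alpha to the C4 carbonyl, is the only acidic C–H of 16. The prenyl alkene rules out peracids, dioxiranes and halogenating agents, so the oxygen must arrive through a carbanion and a boron group (17, 18) that a nucleophilic peroxide oxidises. The gain is a flavone one oxidation level lower with every hydroxyl masked. The demand is deprotonation at −78 °C without opening of ring C.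

**16 from 15.** The O7–Si bond is cut. The ring-forming step leaves O7 as a free, acidic phenol, which must be capped before the amide base is used. The same silyl group as on O5 is chosen so that one reagent removes both at the end.

**15 from 6, 11 and 12.** Three bonds are cut, C4a–C4, C4–C3 and O1–C2. This removes ring C and divides the molecule into a ring A piece, a ring B piece and one carbon, the most convergent division available. The position of the iodine in 6 decides the regiochemistry.

- Carbonylative coupling must beat direct coupling.
- 6-endo closure must beat 5-exo closure.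
- Only one oxygen ortho to the iodine may become nucleophilic.

For the last demand, 6 carries the ortho oxygen next to the methoxy group as an amine-labile acetate, the other ortho oxygen as a bulky, amine-stable triisopropylsilyl ether, and the para oxygen as an acetate that ends as O7–H. The acetates also make the aryl iodide a better partner for oxidative addition than a free, oxidisable iodoresorcinol, which allows a reaction temperature that the prenyl ether tolerates.

**6 from 5, and 5 from 4.** The O–Si bond and then the C–I bond are cut. The iodine must sit between the future O5 and the future O1. In 4 the two positions ortho to the free hydroxyl are related by the mirror plane, so iodination can give only 5. The hydroxyl that directed the iodination is then turned into the blocking silyl ether. The demand is mono-iodination.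

**4 from 2, and 2 from 1.** The C–O bond para to the methoxy group and the two O–acyl bonds are cut. In 2 that carbon bears the only C–H without an ortho substituent, so a sterically controlled C–H borylation (3) followed by C–B oxidation places the third oxygen. The acetates have no aromatic C–H of their own, they leave the new hydroxyl as the only free one (no protecting-group exchange), and they are the groups the ring-forming step needs. This reaches commercial 1 in two steps. The demand is an oxidation of the C–B bond that spares aryl acetates.

**11 from 9, and 9 from 7 and 8.** The triple bond is traced to a formyl group (one-carbon homologation via 10), and the O–C bond of the prenyl ether is cut. The prenyl group goes on at the start of ring B because no later stage offers a lone 4′-hydroxyl. The aldehyde route needs neither palladium nor a silyl alkyne. The demand is base-only conditions, which the prenyl ether tolerates.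

## Other disconnections considered

**Alternative 1:** The cut takes ring B apart at C1′–C2′ and C5′–C6′ and leads back to 2-ethynyl-8-methoxy-4-oxo-4H-chromene-3,5,7-triyl triacetate A1 and (E)-1-methoxy-3-(trimethylsilyloxy)buta-1,3-diene A2. In the forward step the triple bond of A1, whose terminal carbon is made electrophilic by the pyranone, would take up the nucleophilic CH2 terminus of A2. Loss of methanol and of the silyl group would aromatise the adduct to the 4′-phenol 2-(4-hydroxyphenyl)-8-methoxy-4-oxo-4H-chromene-3,5,7-triyl triacetate A3.

- In its favour: the polarity of both partners fixes the hydroxyl para to C1′. The 3-oxygen is in place before the key step, and on this point the alternative is the better plan, since the chosen route must oxidise C3–H late. A3 has a single free hydroxyl, so prenylation would be unambiguous, and the final removal of acetates by mild base is as compatible with the prenyl ether as fluoride is (equal). Two steps would follow the key step against three in the chosen plan (slightly better).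
- Against it here: ring B is the one ring that can be bought in any para pattern, whereas A1 still contains rings A and C with every oxygen placed, the 8-methoxy regiochemistry settled and an alkyne at C2. A1 is also a doubly activated acceptor, so stepwise conjugate addition of the silyl enol ether competes with cycloaddition, and its acetates may migrate on heating. Prenylation of A3 would have to avoid bases that cleave aryl acetates.
- Comparison: on structure the alternative solves none of the oxygen differentiation of ring A. On mechanism it is a thermal pericyclic step with predictable regiochemistry against a catalytic cascade with several branch points. On step economy it forms two bonds of a ring that needs no synthesis, while the chosen step forms three bonds, closes the heterocycle and joins all three building blocks.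

**Alternative 2:** The cut is the C3–C4 bond of a 3-hydroxychroman-4-one and leads back to the dialdehyde 3-methoxy-4,6-bis(methoxymethoxy)-2-{1-[4-(3-methylbut-2-enyloxy)phenyl]-2-oxoethoxy}benzaldehyde A4. In the forward step a triazolium-derived carbene with a weak amine base would add to the aromatic formyl group, and the resulting acyl-anion equivalent would attack the aliphatic formyl group. Ring C would close as trans-3-hydroxy-8-methoxy-5,7-bis(methoxymethoxy)-2-[4-(3-methylbut-2-enyloxy)phenyl]chroman-4-one A5.

- In its favour: the 3-hydroxyl comes with the ring closure, without organolithium chemistry or metal, near room temperature; on this point the alternative is the better plan. O1 is fixed by an ordinary O-alkylation, as unambiguous as the iodine position in 6 (equal).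
- Against it here: A5 is a dihydroflavonol, so C2–C3 must still be dehydrogenated, and the two adjacent stereocentres, whose control is the main asset of the method, are erased. A4 is an alpha-aryl-alpha-aryloxy acetaldehyde that should enolise easily, can expel the phenoxide, and offers the carbene two formyl groups (attack on the aliphatic one would give the transposed ketol). The methoxymethyl ethers need acid for removal, which threatens the prenyl ether through allyl cation formation and opens the path to the 6-methoxy isomer.
- Comparison: on structure one bond and one ring are formed against three bonds and one ring. On mechanism the umpolung step is mild, but its chemoselectivity rests on the relative reactivity of two aldehydes, whereas the chosen cascade follows the fixed order oxidative addition, CO insertion, alkynylation. On step economy A4 needs a formylated ring A piece, a hindered O-alkylation between formyl and methoxy groups and redox adjustment of the side chain, so it is longer before the key step. After it, dehydrogenation and deprotection are two steps against three (equal or slightly better), but with an acid deprotection that the chosen plan avoids.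

**Alternative 3:** The cuts are C4–C4a and O1–C2. C2, C3 and C4 with the 3-oxygen and ring B arrive in ethyl 2-(benzyloxy)-3-[4-(benzyloxy)phenyl]-3-oxopropanoate A7, and ring A arrives as the symmetrical 5-(benzyloxy)-2-methoxybenzene-1,3-diol A6. In the forward step the two would be heated without catalyst to about 240 °C. Ethanol would be lost, ring A acylated at the carbon between a hydroxyl and the benzyloxy group, and cyclodehydration would give 3,5-bis(benzyloxy)-2-[4-(benzyloxy)phenyl]-7-hydroxy-8-methoxychromen-4-one A8.

- In its favour: one step builds ring C with all its substituents from two simple components, without metal or CO. In bonds per step and in the step count to the flavonol core the alternative is better than the chosen plan. The mirror symmetry of A6 makes both acylation sites equivalent and only the hydroxyl next to the methoxy group can close, so the 8-methoxy regiochemistry is as secure as in the chosen plan (equal).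
- Against it here: a prenyl aryl ether cannot be expected to survive 240 °C (Claisen rearrangement, loss of isoprene), which is why O4′ must be a benzyl ether. The benzyl groups of A8 can then be removed only by hydrogenolysis or Lewis acid before the prenyl group exists. The prenyl group would afterwards have to be placed on O4′ of a polyphenol in which O7 is the most acidic and O3 also competes. That selectivity rests on acidity differences alone, or else on extra protecting-group steps that use up the advantage. The thermal condensation also has competing channels: O-acylation, coumarin formation by attack at the ketone carbonyl, thermolysis of benzyl ethers.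
- Comparison: on structure both plans use the same symmetry of ring A; the alternative carries O3 from the start, the chosen plan carries the prenyl ether from the start. On mechanism an uncatalysed condensation at the limit of thermal stability stands against a catalytic cycle at 40 °C. On step economy the alternative is better up to A8 and worse from A8 to the target, where the chosen plan needs three mild steps.

Key step: step 7

Assumption: the two acetates of 6 are treated as protecting groups of the ortho-iodophenol; diethylamine removes them in the flask, so the key step forms the same three bonds and closes the same ring as with the free iodophenol.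

## Route

Step 1
Reactants: 1 2-methoxybenzene-1,3-diol (2-methoxyresorcinol)
Product: 2 2-methoxy-1,3-phenylene diacetate
Conditions: Ac2O (2.5 equiv), pyridine, DMAP (cat.), CH2Cl2, 0 °C → rt
Reagents that add atoms: acetic anhydride, CC(=O)OC(C)=O
Why: DMAP-catalysed O-acetylation (nucleophilic acyl substitution) of both phenols; the acetates carry no aromatic C–H of their own, survive the next steps and are the amine-labile groups needed in the key step.

Step 2
Reactants: 2 2-methoxy-1,3-phenylene diacetate
Product: 4 5-hydroxy-2-methoxy-1,3-phenylene diacetate, via aryl pinacolboronate 3 (not isolated)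
Conditions: [Ir(OMe)(cod)]2 (1.5 mol %), 4,4′-di-tert-butyl-2,2′-bipyridine (3 mol %), B2pin2 (1.0 equiv), THF, 80 °C; evaporation; then KHSO5 (as 2KHSO5·KHSO4·K2SO4), acetone/H2O, 0 °C → rt, 15 min
Reagents that add atoms: potassium peroxymonosulfate, [K+].[O-]S(=O)(=O)OO (oxygen of the new hydroxyl); bis(pinacolato)diboron, CC1(C)OB(OC1(C)C)B1OC(C)(C)C(C)(C)O1 (boryl group of intermediate 3 only)
Why: Sterically controlled iridium-catalysed aromatic C–H borylation, which should enter at the only C–H of 2 without an ortho substituent (para to the methoxy group), followed by oxidation of the C–B bond with peroxymonosulfate (aryl shift from boron to oxygen) under non-basic conditions that leave the acetates in place.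

Step 3
Reactants: 4 5-hydroxy-2-methoxy-1,3-phenylene diacetate
Product: 5 5-hydroxy-4-iodo-2-methoxy-1,3-phenylene diacetate
Conditions: NIS (1.0 equiv, in portions), TsOH·H2O (10 mol %), MeCN, −20 → 0 °C, dark
Reagents that add atoms: N-iodosuccinimide, O=C1CCC(=O)N1I
Why: Electrophilic aromatic iodination ortho to the free hydroxyl (its para position is the methoxy-bearing carbon); the two ortho positions are related by the mirror plane of 4, so only one mono-iodide can form, and one equivalent of reagent at low temperature should hold the reaction at that stage.

Step 4
Reactants: 5 5-hydroxy-4-iodo-2-methoxy-1,3-phenylene diacetate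
Product: 6 4-iodo-2-methoxy-5-(triisopropylsilyloxy)-1,3-phenylene diacetate
Conditions: iPr3SiOTf (1.2 equiv), 2,6-lutidine (2 equiv), CH2Cl2, 0 °C
Reagents that add atoms: triisopropylsilyl trifluoromethanesulfonate, CC(C)[Si](C(C)C)(C(C)C)OS(=O)(=O)C(F)(F)F
Why: Silylation of a phenol with a silyl triflate and a hindered pyridine base; the bulky, amine-stable triisopropylsilyl ether locks the future O5 out of the ring closure, and imidazole-free conditions avoid acetyl transfer from the aryl acetates.

Step 5
Reactants: 7 4-hydroxybenzaldehyde, 8 1-bromo-3-methylbut-2-ene (prenyl bromide)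
Product: 9 4-(3-methylbut-2-enyloxy)benzaldehyde
Conditions: K2CO3 (1.5 equiv), acetone, reflux
Reagents that add atoms: none
Why: Williamson ether synthesis (SN2 of the phenoxide at the primary allylic bromide), which places the prenyl group before any stage at which four hydroxyls would have to be told apart.

Step 6
Reactants: 9 4-(3-methylbut-2-enyloxy)benzaldehyde
Product: 11 1-ethynyl-4-(3-methylbut-2-enyloxy)benzene, via diazoalkene 10 (not isolated)
Conditions: dimethyl (1-diazo-2-oxopropyl)phosphonate (1.3 equiv), K2CO3 (2 equiv), MeOH, 0 °C → rt
Reagents that add atoms: dimethyl (1-diazo-2-oxopropyl)phosphonate, CC(=O)C(=[N+]=[N-])P(=O)(OC)OC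
Why: Seyferth–Gilbert homologation in the Ohira–Bestmann variant: methanolysis of the acetyl group frees the diazomethylphosphonate anion, Horner–Wadsworth–Emmons-type olefination of 9 gives 10, and loss of N2 with 1,2-hydrogen shift gives the terminal alkyne under mild base that leaves the prenyl ether untouched.

Step 7
Reactants: 6 4-iodo-2-methoxy-5-(triisopropylsilyloxy)-1,3-phenylene diacetate, 11 1-ethynyl-4-(3-methylbut-2-enyloxy)benzene (1.5 equiv), 12 carbon monoxide
Product: 15 7-hydroxy-8-methoxy-2-[4-(3-methylbut-2-enyloxy)phenyl]-5-(triisopropylsilyloxy)chromen-4-one, via acetoxy ynone 13 (not isolated), via enaminone 14 (not isolated)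
Conditions: PdCl2(PPh3)2 (5 mol %), 1,3-bis(diphenylphosphino)propane (5 mol %), thiourea (5 mol %), DBU (3 equiv), Et2NH (solvent, degassed), CO (1 atm), 40 °C, 48 h; aq. NH4Cl
Reagents that add atoms: diethylamine, CCNCC (amino group of intermediate 14 only; released again on ring closure)
Why: PdCl2(PPh3)2 is reduced in the flask to zerovalent palladium, which inserts into the C–I bond of 6 (the acetates keep the arene electron-poor enough for this at 40 °C); CO insertion gives an aroyl–palladium species, and transfer of the amine-deprotonated alkyne 11 with reductive elimination gives ynone 13, forming C4a–C4 and C4–C3. Diethylamine then adds to the triple bond of 13 and removes both acetyl groups by aminolysis, giving the ortho-hydroxyaryl enaminone 14. The freed phenol attacks the amine-bearing carbon and expels diethylamine, a net 6-endo-dig oxa-Michael closure by addition–elimination that forms O1–C2 and closes ring C as the 4-pyranone. The closest known reaction type is the palladium-catalysed carbonylative Sonogashira coupling–cyclisation of ortho-iodophenols and their acetates with terminal alkynes to flavones. No stereocentre is formed. Three selectivities are needed: carbonylative over direct coupling (which would end in a benzofuran) is secured by the CO atmosphere, the absence of copper and the chelating phosphine–thiourea ligand set; 6-endo closure to the flavone over 5-exo closure to the aurone is secured by the secondary amine, since the enaminone can be displaced only at its beta carbon; and closure through the right oxygen is secured by the substrate, since of the two oxygens ortho to the iodine only the one next to the methoxy group is an amine-labile acetate while the other is an amine-stable silyl ether, and the para acetate, which ends as the free 7-hydroxyl, cannot reach C2. The low temperature also keeps the prenyl ether away from palladium–allyl cleavage and Claisen rearrangement.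

Step 8
Reactants: 15 7-hydroxy-8-methoxy-2-[4-(3-methylbut-2-enyloxy)phenyl]-5-(triisopropylsilyloxy)chromen-4-one
Product: 16 8-methoxy-2-[4-(3-methylbut-2-enyloxy)phenyl]-5,7-bis(triisopropylsilyloxy)chromen-4-one
Conditions: iPr3SiCl (1.5 equiv), imidazole (3 equiv), DMF, rt
Reagents that add atoms: chlorotriisopropylsilane, CC(C)[Si](Cl)(C(C)C)C(C)C
Why: Imidazole-promoted silylation of the acidic, unhindered 7-hydroxyl; it removes the only acidic O–H before the lithiation and gives both phenols the same fluoride-labile group.

Step 9
Reactants: 16 8-methoxy-2-[4-(3-methylbut-2-enyloxy)phenyl]-5,7-bis(triisopropylsilyloxy)chromen-4-one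
Product: 19 3-hydroxy-8-methoxy-2-[4-(3-methylbut-2-enyloxy)phenyl]-5,7-bis(triisopropylsilyloxy)chromen-4-one, via 3-lithioflavone 17 (not isolated), via lithium trimethoxyborate 18 (not isolated)
Conditions: LiN(iPr)2 (1.5 equiv), THF, −78 °C, 20 min; B(OMe)3 (3 equiv), −78 → 0 °C; then 30% H2O2, aq. NaHCO3, 0 °C → rt
Reagents that add atoms: hydrogen peroxide, OO (oxygen of the 3-hydroxyl); trimethyl borate, COB(OC)OC (boron group of intermediate 18 only)
Why: Deprotonation of the vinylic C3–H (alpha to the C4 carbonyl, the most acidic C–H of 16) by a hindered lithium amide, trapping of 17 with trimethyl borate and oxidation of the C–B bond of 18 by hydroperoxide anion (shift from boron to oxygen), the known lithiation–borylation–oxidation of flavones to flavonols; the oxidant is nucleophilic, so the electron-rich prenyl alkene, which a peracid or dioxirane would epoxidise, should be left alone.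

Step 10
Reactants: 19 3-hydroxy-8-methoxy-2-[4-(3-methylbut-2-enyloxy)phenyl]-5,7-bis(triisopropylsilyloxy)chromen-4-one
Product: 20 3,5,7-trihydroxy-8-methoxy-2-[4-(3-methylbut-2-enyloxy)phenyl]chromen-4-one (3,5,7-trihydroxy-8-methoxy-4′-prenyloxyflavone)
Conditions: Bu4NF (2.5 equiv), AcOH (2.5 equiv), THF, 0 °C → rt, argon
Reagents that add atoms: none
Why: Fluoride-induced cleavage of both aryl silyl ethers (Si–F bond formation, phenoxide leaving groups), buffered with acetic acid so that the air-sensitive flavonol polyanion does not build up; neither acid strong enough to ionise the allylic ether nor hydrogen is used, so the prenyl group survives.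

## Compound list

1 | 2-methoxybenzene-1,3-diol (2-methoxyresorcinol) | COc1c(O)cccc1O | starting material
2 | 2-methoxy-1,3-phenylene diacetate | COc1c(OC(C)=O)cccc1OC(C)=O | intermediate
3 | 2-methoxy-5-(4,4,5,5-tetramethyl-1,3,2-dioxaborolan-2-yl)-1,3-phenylene diacetate (not isolated) | COc1c(OC(C)=O)cc(B2OC(C)(C)C(C)(C)O2)cc1OC(C)=O | intermediate
4 | 5-hydroxy-2-methoxy-1,3-phenylene diacetate | COc1c(OC(C)=O)cc(O)cc1OC(C)=O | intermediate
5 | 5-hydroxy-4-iodo-2-methoxy-1,3-phenylene diacetate | COc1c(OC(C)=O)cc(O)c(I)c1OC(C)=O | intermediate
6 | 4-iodo-2-methoxy-5-(triisopropylsilyloxy)-1,3-phenylene diacetate | COc1c(OC(C)=O)cc(O[Si](C(C)C)(C(C)C)C(C)C)c(I)c1OC(C)=O | intermediate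
7 | 4-hydroxybenzaldehyde | O=Cc1ccc(O)cc1 | starting material
8 | 1-bromo-3-methylbut-2-ene (prenyl bromide) | CC(C)=CCBr | starting material
9 | 4-(3-methylbut-2-enyloxy)benzaldehyde | O=Cc1ccc(OCC=C(C)C)cc1 | intermediate
10 | 1-(2-diazoethenyl)-4-(3-methylbut-2-enyloxy)benzene (not isolated) | [N-]=[N+]=C=Cc1ccc(OCC=C(C)C)cc1 | intermediate
11 | 1-ethynyl-4-(3-methylbut-2-enyloxy)benzene | C#Cc1ccc(OCC=C(C)C)cc1 | intermediate
12 | carbon monoxide | [C-]#[O+] | starting material
13 | 2-methoxy-4-{3-[4-(3-methylbut-2-enyloxy)phenyl]prop-2-ynoyl}-5-(triisopropylsilyloxy)-1,3-phenylene diacetate (not isolated) | COc1c(OC(C)=O)cc(O[Si](C(C)C)(C(C)C)C(C)C)c(C(=O)C#Cc2ccc(OCC=C(C)C)cc2)c1OC(C)=O | intermediate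
14 | 3-(diethylamino)-1-[2,4-dihydroxy-3-methoxy-6-(triisopropylsilyloxy)phenyl]-3-[4-(3-methylbut-2-enyloxy)phenyl]prop-2-en-1-one (not isolated; double-bond geometry not fixed and lost on ring closure) | COc1c(O)cc(O[Si](C(C)C)(C(C)C)C(C)C)c(C(=O)C=C(N(CC)CC)c2ccc(OCC=C(C)C)cc2)c1O | intermediate
15 | 7-hydroxy-8-methoxy-2-[4-(3-methylbut-2-enyloxy)phenyl]-5-(triisopropylsilyloxy)chromen-4-one | COc1c(O)cc(O[Si](C(C)C)(C(C)C)C(C)C)c2c(=O)cc(-c3ccc(OCC=C(C)C)cc3)oc12 | intermediate
16 | 8-methoxy-2-[4-(3-methylbut-2-enyloxy)phenyl]-5,7-bis(triisopropylsilyloxy)chromen-4-one | COc1c(O[Si](C(C)C)(C(C)C)C(C)C)cc(O[Si](C(C)C)(C(C)C)C(C)C)c2c(=O)cc(-c3ccc(OCC=C(C)C)cc3)oc12 | intermediate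
17 | {8-methoxy-2-[4-(3-methylbut-2-enyloxy)phenyl]-4-oxo-5,7-bis(triisopropylsilyloxy)chromen-3-yl}lithium (not isolated) | COc1c(O[Si](C(C)C)(C(C)C)C(C)C)cc(O[Si](C(C)C)(C(C)C)C(C)C)c2c(=O)c([Li])c(-c3ccc(OCC=C(C)C)cc3)oc12 | intermediate
18 | lithium trimethoxy{8-methoxy-2-[4-(3-methylbut-2-enyloxy)phenyl]-4-oxo-5,7-bis(triisopropylsilyloxy)chromen-3-yl}borate (not isolated) | [Li+].COc1c(O[Si](C(C)C)(C(C)C)C(C)C)cc(O[Si](C(C)C)(C(C)C)C(C)C)c2c(=O)c([B-](OC)(OC)OC)c(-c3ccc(OCC=C(C)C)cc3)oc12 | intermediate
19 | 3-hydroxy-8-methoxy-2-[4-(3-methylbut-2-enyloxy)phenyl]-5,7-bis(triisopropylsilyloxy)chromen-4-one | COc1c(O[Si](C(C)C)(C(C)C)C(C)C)cc(O[Si](C(C)C)(C(C)C)C(C)C)c2c(=O)c(O)c(-c3ccc(OCC=C(C)C)cc3)oc12 | intermediate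
20 | 3,5,7-trihydroxy-8-methoxy-2-[4-(3-methylbut-2-enyloxy)phenyl]chromen-4-one | COc1c(O)cc(O)c2c(=O)c(O)c(-c3ccc(OCC=C(C)C)cc3)oc12 | target

## Step count and least certain steps

Total step count: 10. Longest linear sequence: 8 steps (steps 1–4 and 7–10, from 1 to 20); the alkyne branch (steps 5 and 6) has 2 steps.

**Step 7 (key step).** Three processes are the most likely to go wrong:

- loss of the prenyl group by palladium–allyl formation with diethylamine as acceptor;
- direct, non-carbonylative coupling followed by 5-endo closure;
- early aminolysis of the ortho acetate, which would leave an electron-rich iodophenoxide that inserts palladium slowly, together with slow removal of the silyl group at O5 by the amidine base, which would let the wrong oxygen close.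

The fallback sets out from 6 and comes back at 15, and it separates the palladium chemistry from the ring closure. Carbonylative Sonogashira coupling of 6 with 11 without any secondary amine (PdCl2(PPh3)2, CuI cat., Et3N, CO 1 atm, THF, rt) should stop at the acetoxy ynone 13, which is isolated. Palladium-free treatment of 13 with Et2NH in EtOH at room temperature should then remove the acetates, add to the triple bond and close ring C to 15. No compound outside the compound list is made.

**Step 9.** The lithiated species 17 may open ring C by beta-elimination of the ring oxygen or attack unreacted 16. Protodeboronation of 18 before oxidation and partial silyl loss in the peroxide medium are further risks. The fallback sets out from 16 and comes back at 19, and it replaces the ionic carbanion by a covalent organozinc and a catalytic C–B bond formation: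

- zincation at C3 with TMPZnCl·LiCl (THF, 25 °C) to the 3-(chlorozincio)flavone F1;
- iodolysis (I2, 1.0 equiv, −20 °C) to the 3-iodoflavone F2;
- Miyaura borylation (B2pin2, PdCl2(dppf), KOAc, dioxane, 80 °C) to the 3-pinacolboronate F3;
- oxidation with NaBO3·4H2O in THF/H2O to 19.

**Step 2.** Borylation may stall or spread to the positions next to the acetoxy groups, and the electron-rich phenol may be over-oxidised or lose an acetate in the oxidation. No compound of the route offers another entry to the position para to the methoxy group, so this fallback cannot set out from a compound of the route. It replaces steps 1–4, sets out from commercial methyl 3,5-dihydroxy-4-methoxybenzoate F4 and comes back at 6, by classical steps: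

- benzylation (BnBr, K2CO3, DMF) to methyl 3,5-bis(benzyloxy)-4-methoxybenzoate F5;
- reduction (LiAlH4, THF) to [3,5-bis(benzyloxy)-4-methoxyphenyl]methanol F6;
- oxidation (MnO2, CH2Cl2) to 3,5-bis(benzyloxy)-4-methoxybenzaldehyde F7;
- Baeyer–Villiger (Dakin-type) oxidation with mCPBA to 3,5-bis(benzyloxy)-4-methoxyphenyl formate F8, and methanolysis (K2CO3, MeOH) to 3,5-bis(benzyloxy)-4-methoxyphenol F9;
- silylation (iPr3SiCl, imidazole, DMF) to [3,5-bis(benzyloxy)-4-methoxyphenoxy]triisopropylsilane F10;
- hydrogenolysis (H2, Pd/C, EtOAc) to 2-methoxy-5-(triisopropylsilyloxy)benzene-1,3-diol F11;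
- mono-iodination (NIS, CH2Cl2, −78 °C) to 4-iodo-2-methoxy-5-(triisopropylsilyloxy)benzene-1,3-diol F12;
- acetylation (Ac2O, pyridine) to 6.

**Step 3.** Mono-selectivity may be lost, because the two ortho positions of the phenol are equivalent and the first iodine deactivates the second only weakly. Forcing the reagent may oxidise the para-methoxyphenol. The fallback sets out from 4 and comes back at 6 by reversing iodination and silylation. Silylation of 4 (iPr3SiOTf, 2,6-lutidine, CH2Cl2) gives 2-methoxy-5-(triisopropylsilyloxy)-1,3-phenylene diacetate F13. Iodination of this much less activated aryl silyl ether (NIS, CF3CO2H cat., MeCN, rt) needs acid activation for each substitution, so the first iodine and the bulky silyl ether should stop a second one, and 6 is obtained directly.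

## Further compounds

F0 | step 7 | none | none
F1 | step 9 | chloro{8-methoxy-2-[4-(3-methylbut-2-enyloxy)phenyl]-4-oxo-5,7-bis(triisopropylsilyloxy)chromen-3-yl}zinc | COc1c(O[Si](C(C)C)(C(C)C)C(C)C)cc(O[Si](C(C)C)(C(C)C)C(C)C)c2c(=O)c([Zn]Cl)c(-c3ccc(OCC=C(C)C)cc3)oc12
F2 | step 9 | 3-iodo-8-methoxy-2-[4-(3-methylbut-2-enyloxy)phenyl]-5,7-bis(triisopropylsilyloxy)chromen-4-one | COc1c(O[Si](C(C)C)(C(C)C)C(C)C)cc(O[Si](C(C)C)(C(C)C)C(C)C)c2c(=O)c(I)c(-c3ccc(OCC=C(C)C)cc3)oc12
F3 | step 9 | 8-methoxy-2-[4-(3-methylbut-2-enyloxy)phenyl]-3-(4,4,5,5-tetramethyl-1,3,2-dioxaborolan-2-yl)-5,7-bis(triisopropylsilyloxy)chromen-4-one | COc1c(O[Si](C(C)C)(C(C)C)C(C)C)cc(O[Si](C(C)C)(C(C)C)C(C)C)c2c(=O)c(B3OC(C)(C)C(C)(C)O3)c(-c3ccc(OCC=C(C)C)cc3)oc12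
F4 | step 2 | methyl 3,5-dihydroxy-4-methoxybenzoate | COC(=O)c1cc(O)c(OC)c(O)c1
F5 | step 2 | methyl 3,5-bis(benzyloxy)-4-methoxybenzoate | COC(=O)c1cc(OCc2ccccc2)c(OC)c(OCc2ccccc2)c1
F6 | step 2 | [3,5-bis(benzyloxy)-4-methoxyphenyl]methanol | COc1c(OCc2ccccc2)cc(CO)cc1OCc1ccccc1
F7 | step 2 | 3,5-bis(benzyloxy)-4-methoxybenzaldehyde | COc1c(OCc2ccccc2)cc(C=O)cc1OCc1ccccc1
F8 | step 2 | 3,5-bis(benzyloxy)-4-methoxyphenyl formate | COc1c(OCc2ccccc2)cc(OC=O)cc1OCc1ccccc1
F9 | step 2 | 3,5-bis(benzyloxy)-4-methoxyphenol | COc1c(OCc2ccccc2)cc(O)cc1OCc1ccccc1
F10 | step 2 | [3,5-bis(benzyloxy)-4-methoxyphenoxy]triisopropylsilane | COc1c(OCc2ccccc2)cc(O[Si](C(C)C)(C(C)C)C(C)C)cc1OCc1ccccc1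
F11 | step 2 | 2-methoxy-5-(triisopropylsilyloxy)benzene-1,3-diol | COc1c(O)cc(O[Si](C(C)C)(C(C)C)C(C)C)cc1O
F12 | step 2 | 4-iodo-2-methoxy-5-(triisopropylsilyloxy)benzene-1,3-diol | COc1c(O)cc(O[Si](C(C)C)(C(C)C)C(C)C)c(I)c1O
F13 | step 3 | 2-methoxy-5-(triisopropylsilyloxy)-1,3-phenylene diacetate | COc1c(OC(C)=O)cc(O[Si](C(C)C)(C(C)C)C(C)C)cc1OC(C)=O
A1 | alternative 1 | 2-ethynyl-8-methoxy-4-oxo-4H-chromene-3,5,7-triyl triacetate | COc1c(OC(C)=O)cc(OC(C)=O)c2c(=O)c(OC(C)=O)c(C#C)oc12
A2 | alternative 1 | (E)-1-methoxy-3-(trimethylsilyloxy)buta-1,3-diene | CO/C=C/C(=C)O[Si](C)(C)C
A3 | alternative 1 | 2-(4-hydroxyphenyl)-8-methoxy-4-oxo-4H-chromene-3,5,7-triyl triacetate | COc1c(OC(C)=O)cc(OC(C)=O)c2c(=O)c(OC(C)=O)c(-c3ccc(O)cc3)oc12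
A4 | alternative 2 | 3-methoxy-4,6-bis(methoxymethoxy)-2-{1-[4-(3-methylbut-2-enyloxy)phenyl]-2-oxoethoxy}benzaldehyde (racemic) | COCOc1cc(OCOC)c(OC)c(OC(C=O)c2ccc(OCC=C(C)C)cc2)c1C=O
A5 | alternative 2 | trans-3-hydroxy-8-methoxy-5,7-bis(methoxymethoxy)-2-[4-(3-methylbut-2-enyloxy)phenyl]chroman-4-one (racemic; 2R,3R enantiomer drawn) | COCOc1cc(OCOC)c(OC)c2c1C(=O)[C@H](O)[C@@H](c1ccc(OCC=C(C)C)cc1)O2
A6 | alternative 3 | 5-(benzyloxy)-2-methoxybenzene-1,3-diol | COc1c(O)cc(OCc2ccccc2)cc1O
A7 | alternative 3 | ethyl 2-(benzyloxy)-3-[4-(benzyloxy)phenyl]-3-oxopropanoate (racemic) | CCOC(=O)C(OCc1ccccc1)C(=O)c1ccc(OCc2ccccc2)cc1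
A8 | alternative 3 | 3,5-bis(benzyloxy)-2-[4-(benzyloxy)phenyl]-7-hydroxy-8-methoxychromen-4-one | COc1c(O)cc(OCc2ccccc2)c2c(=O)c(OCc3ccccc3)c(-c3ccc(OCc4ccccc4)cc3)oc12
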